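**Retrosynthetic overview**
- The target is the mono-reduction product of the C2-symmetric 4,4'-diketone, whose two carbonyls are equivalent.
- The diketone is cut at both C5–C6 ring bonds and both C7=C8 bonds: two acyclic keto vinylphosphonium salts plus the C20 crocetin dialdehyde.
- Each enamine Michael closure onto the vinylphosphonium carbon makes one cyclohexanone and leaves the phosphonium that becomes the ylide. Ring A and ring B therefore form together in one flask, and no ring exists before that operation.
- The vinylphosphonium salt comes from an (E)-vinyl iodide, that from 2,2-dimethyl-5-oxoheptanal, and that from isobutyraldehyde and ethyl vinyl ketone.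

Assumption: all-E crocetin dialdehyde is bought as a catalogue C20 building block, and the enantiomer of the amine–thiourea is chosen to give the 6S ring.

**Step 1**
Reactants: 1 2-methylpropanal (isobutyraldehyde); 2 pent-1-en-3-one (ethyl vinyl ketone)
Product: 3 2,2-dimethyl-5-oxoheptanal
Conditions: Et2NSiMe3 (20 mol%), MeCN, 25 °C
Reagents that add atoms: none
Why: amine-catalysed Michael addition of the α-branched aldehyde to the vinyl ketone stops at the 1,5-keto aldehyde under these neutral conditions, and no stereocenter is formed.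

**Step 2**
Reactants: 3 2,2-dimethyl-5-oxoheptanal
Product: 4 (7E)-8-iodo-6,6-dimethyloct-7-en-3-one
Conditions: CHI3, CrCl2, THF, 0 → 25 °C
Reagents that add atoms: iodoform, IC(I)I
Why: the Takai iodo-olefination attacks only the aldehyde, leaves the ketone alone, and gives the E alkenyl iodide, especially from α-quaternary aldehydes.

**Step 3**
Reactants: 4 (7E)-8-iodo-6,6-dimethyloct-7-en-3-one
Product: 5 [(1E)-3,3-dimethyl-6-oxooct-1-en-1-yl]triphenylphosphonium iodide
Conditions: PPh3, Pd(PPh3)4 (3 mol%), toluene, 100 °C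
Reagents that add atoms: triphenylphosphine, c1ccc(cc1)P(c1ccccc1)c1ccccc1
Why: palladium-catalysed C–P cross-coupling (oxidative addition of the alkenyl iodide to zerovalent palladium, then C–P reductive elimination) gives the alkenylphosphonium salt with retention of the E geometry, and the quaternary γ-carbon rules out isomerisation to an allyl salt.

**Step 4**
Reactants: 5 [(1E)-3,3-dimethyl-6-oxooct-1-en-1-yl]triphenylphosphonium iodide (2.1 equiv); 6 crocetin dialdehyde [(2E,4E,6E,8E,10E,12E,14E)-2,6,11,15-tetramethylhexadeca-2,4,6,8,10,12,14-heptaenedial]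
Product: 9 (5S,6S,5'S,6'S)-5,6,5',6'-tetrahydro-β,β-carotene-4,4'-dione, via cyclised phosphonium iodide 7 (not isolated), via phosphorus ylide 8 (not isolated)
Conditions: a) 1-(trans-2-aminocyclohexyl)-3-[3,5-bis(trifluoromethyl)phenyl]thiourea (20 mol%, the enantiomer that delivers 6S), PhCO2H (20 mol%), CH2Cl2, 25 °C; b) solvent switch to THF, 6 (0.48 equiv), KOt-Bu, −78 → 0 °C; c) I2 (2 mol%), CH2Cl2–hexane, daylight, 25 °C, then crystallisation
Reagents that add atoms: none
Why: Proposed new method: the primary amine forms the enamine of the ethyl ketone, whose C5 adds 6-exo (Michael addition) to the tethered vinylphosphonium carbon C6 while the thiourea holds the iodide–phosphonium ion pair so that one face is attacked (6S), hydrolysis gives 7 with C5 equilibrated to the trans 5S centre, KOt-Bu then gives ylide 8 which olefinates both aldehydes of 6 (Wittig reaction) and iodine turns any hindered 7Z bond into 7E; the closest known chemistry is the Schweizer conjugate addition to vinylphosphonium salts followed by Wittig olefination, amine–thiourea Michael additions of ketones, and carotenoid Wittig couplings of keto phosphonium salts, and the double coupling raises the enantiomeric purity of 9 because the minor ring enantiomer ends mainly in a separable meso-like diastereomer.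

**Step 5**
Reactants: 9 (5S,6S,5'S,6'S)-5,6,5',6'-tetrahydro-β,β-carotene-4,4'-dione
Product: 10 (4S,5S,6S,5'S,6'S)-4-hydroxy-5,6,5',6'-tetrahydro-β,β-caroten-4'-one
Conditions: NaBH4 (0.3 equiv), CeCl3·7H2O (1 equiv), MeOH–THF, −40 °C
Reagents that add atoms: none
Why: in this Luche-type reduction, axial hydride attack on the cyclohexanone (chain and 5-methyl equatorial) gives the equatorial 4S alcohol, trans to the 5-methyl and cis to the chain; the two carbonyls of C2-symmetric 9 are equivalent, so substoichiometric hydride gives 10 statistically, with 9 and the diol separated and recycled.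

**Compound list**
1 | 2-methylpropanal | CC(C)C=O | starting material
2 | pent-1-en-3-one | CCC(=O)C=C | starting material
3 | 2,2-dimethyl-5-oxoheptanal | CCC(=O)CCC(C)(C)C=O | intermediate
4 | (7E)-8-iodo-6,6-dimethyloct-7-en-3-one | CCC(=O)CCC(C)(C)/C=C/I | intermediate
5 | [(1E)-3,3-dimethyl-6-oxooct-1-en-1-yl]triphenylphosphonium iodide | CCC(=O)CCC(C)(C)/C=C/[P+](c1ccccc1)(c1ccccc1)c1ccccc1.[I-] | intermediate
6 | crocetin dialdehyde | O=C/C(C)=C/C=C/C(C)=C/C=C/C=C(C)/C=C/C=C(C)/C=O | starting material
7 | {[(1S,6S)-2,2,6-trimethyl-5-oxocyclohexyl]methyl}triphenylphosphonium iodide | [I-].c1ccc(cc1)[P+](c1ccccc1)(c1ccccc1)C[C@H]1[C@H](C)C(=O)CCC1(C)C | intermediate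
8 | (2S,3S)-2,4,4-trimethyl-3-[(triphenyl-λ5-phosphanylidene)methyl]cyclohexan-1-one | c1ccc(cc1)P(c1ccccc1)(c1ccccc1)=C[C@H]1[C@H](C)C(=O)CCC1(C)C | intermediate
9 | (5S,6S,5'S,6'S)-5,6,5',6'-tetrahydro-β,β-carotene-4,4'-dione | CC(/C=C/C=C(C)/C=C/[C@H]1[C@H](C)C(=O)CCC1(C)C)=C\C=C\C=C(C)\C=C\C=C(C)\C=C\[C@H]1[C@H](C)C(=O)CCC1(C)C | intermediate
10 | (4S,5S,6S,5'S,6'S)-4-hydroxy-5,6,5',6'-tetrahydro-β,β-caroten-4'-one | CC(/C=C/C=C(C)/C=C/[C@H]1[C@H](C)[C@@H](O)CCC1(C)C)=C\C=C\C=C(C)\C=C\C=C(C)\C=C\[C@H]1[C@H](C)C(=O)CCC1(C)C | target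

**Totals**
Total step count: 5. Longest linear sequence: 5 (1 → 3 → 4 → 5 → 9 → 10).

**Steps most likely to fail**

Step 4 is the weakest. The enamine must add to a hindered vinylphosphonium carbon, the enantioselectivity is unproven, and ylide 8 can reopen by retro-Michael reaction before it meets the aldehyde. The fallback sets out from 1 and comes back at 9; it closes the ring first and brings the side chain in by conjugate addition. Robinson annulation of 1 with but-3-en-2-one (pyrrolidine, then aqueous HCl) gives 4,4-dimethylcyclohex-2-en-1-one F1. Copper-catalysed asymmetric conjugate addition of a vinylalane (vinylmagnesium bromide and Me2AlCl, Cu(OTf)2, chiral phosphoramidite of the enantiomer that gives the 3S centre), with methylation of the enolate in the same flask (MeLi, MeI), gives (2S,3S)-2,4,4-trimethyl-3-vinylcyclohexan-1-one F2. Heck coupling of F2 with (E)-3-iodobut-2-en-1-ol (Pd(OAc)2, Ag2CO3, DMF) gives (2S,3S)-3-[(1E,3E)-5-hydroxy-3-methylpenta-1,3-dien-1-yl]-2,4,4-trimethylcyclohexan-1-one F3. PPh3·HBr in methanol turns F3 into {(2E,4E)-3-methyl-5-[(1S,6S)-2,2,6-trimethyl-5-oxocyclohexyl]penta-2,4-dien-1-yl}triphenylphosphonium bromide F4. Double Wittig reaction of F4 with 2,7-dimethylocta-2,4,6-trienedial (NaOMe, CH2Cl2–MeOH) gives 9.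

Step 3 may be slow because the alkenyl iodide carries a quaternary carbon next to the double bond. The fallback sets out from 3 and comes back at 5, bypassing 4. PPh3 and (iodomethyl)trimethylsilane give triphenyl[(trimethylsilyl)methyl]phosphonium iodide F5. KHMDS at −78 °C gives triphenyl[(trimethylsilyl)methylidene]-λ5-phosphane F6. F6 adds to the aldehyde of 3 and the adduct collapses by Peterson elimination of silanolate rather than of Ph3PO, which gives 5 after work-up with aqueous NaI.

Step 5 is statistical and gives at best about half of the material per pass. The fallback sets out from 5 and comes back at 10; it builds the two ends separately. Step 4 is stopped after stage a) and 7 is isolated by crystallisation. One half of 7 is reduced with NaBH4 and CeCl3·7H2O to {[(1S,5S,6S)-5-hydroxy-2,2,6-trimethylcyclohexyl]methyl}triphenylphosphonium iodide F7. The other half is converted into 8 (KOt-Bu) and treated with an excess of 6 (3 equiv) to give (2E,4E,6E,8E,10E,12E,14E,16E)-2,6,11,15-tetramethyl-17-[(1S,6S)-2,2,6-trimethyl-5-oxocyclohexyl]heptadeca-2,4,6,8,10,12,14,16-octaenal F8. Wittig reaction of F8 with F7 (KOt-Bu, 2 equiv), then iodine isomerisation, gives 10 without a statistical reduction.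

**Further compounds**
F1 | step 4 | 4,4-dimethylcyclohex-2-en-1-one | CC1(C)CCC(=O)C=C1
F2 | step 4 | (2S,3S)-2,4,4-trimethyl-3-vinylcyclohexan-1-one | C=C[C@H]1[C@H](C)C(=O)CCC1(C)C
F3 | step 4 | (2S,3S)-3-[(1E,3E)-5-hydroxy-3-methylpenta-1,3-dien-1-yl]-2,4,4-trimethylcyclohexan-1-one | OC/C=C(C)/C=C/[C@H]1[C@H](C)C(=O)CCC1(C)C
F4 | step 4 | {(2E,4E)-3-methyl-5-[(1S,6S)-2,2,6-trimethyl-5-oxocyclohexyl]penta-2,4-dien-1-yl}triphenylphosphonium bromide | [Br-].c1ccc(cc1)[P+](c1ccccc1)(c1ccccc1)C/C=C(C)/C=C/[C@H]1[C@H](C)C(=O)CCC1(C)C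
F5 | step 3 | triphenyl[(trimethylsilyl)methyl]phosphonium iodide | [I-].C[Si](C)(C)C[P+](c1ccccc1)(c1ccccc1)c1ccccc1
F6 | step 3 | triphenyl[(trimethylsilyl)methylidene]-λ5-phosphane | C[Si](C)(C)C=P(c1ccccc1)(c1ccccc1)c1ccccc1
F7 | step 5 | {[(1S,5S,6S)-5-hydroxy-2,2,6-trimethylcyclohexyl]methyl}triphenylphosphonium iodide | [I-].c1ccc(cc1)[P+](c1ccccc1)(c1ccccc1)C[C@H]1[C@H](C)[C@@H](O)CCC1(C)C
F8 | step 5 | (2E,4E,6E,8E,10E,12E,14E,16E)-2,6,11,15-tetramethyl-17-[(1S,6S)-2,2,6-trimethyl-5-oxocyclohexyl]heptadeca-2,4,6,8,10,12,14,16-octaenal | O=C/C(C)=C/C=C/C(C)=C/C=C/C=C(C)/C=C/C=C(C)/C=C/[C@H]1[C@H](C)C(=O)CCC1(C)C
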